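## Structural features

The target 8 is an unsymmetrical benzil. A 4-methoxyphenyl ring and a 2,2-dimethyl-2H-chromene are joined through a C(=O)–C(=O) unit that sits on chromene C6. The benzene ring of the chromene is a pentasubstituted phloroglucinol in which the three oxygens all differ: the oxygen on C8a is the pyran O1, the oxygen on C5 is a methyl ether, and the oxygen on C7 is a free, chelated phenol. Only C8 carries hydrogen. There is no stereocentre, no stereogenic double bond and no resolvable axis, so the compound is achiral. The fragile groups are the electron-rich C3=C4 olefin of the pyran ring (acid, electrophilic oxidants, UV light) and the α-diketone (peroxide cleavage, benzilic acid rearrangement, ring–chain tautomerism with the five-membered hemiketal formed by the C7 hydroxyl). The real difficulty is the substitution pattern. The diketone must stand between the two oxygenated carbons C5 and C7, the pyran carbon C4a must lie next to the OMe-bearing C5, and of the two nearly equivalent oxygens ortho to the acyl group only the one on C5 may be methylated. The key step exploits the five-atom array O(on C7)–C7–C6–C(=O)–C(=O)Ar. This array is a γ-pyrone ring short of one carbon, because a CH placed between the phenol oxygen and the anisyl-bearing carbonyl carbon restores ring C of an isoflavone, the presumed biogenetic parent of natural benzils. In that isoflavone the oxygen that must end free is locked in the ring, the oxygen that must be methylated is a free hydroxyl, and the carbon that must carry the pyran lies between two hydroxyl groups.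

## Logic of the disconnections

Locants: plain locants follow the 2H-chromene numbering of 8. Locants with the prefix i- follow the isoflavone numbering used for 1, 3, 4 and 5. The mapping is i-O1 = O on C7, i-C8a = C7, i-C8 = C8, i-C7 = C8a, i-C6 = C4a, i-C5 = C5, i-C4a = C6, i-C4 = aroyl C=O, i-C3 = anisoyl C=O. In one sentence, the α-diketone and the free phenol are released together by oxidative excision of i-C2 from the γ-pyrone ring of 5.

**8 ⇒ 5 (by way of 7 and 6).**
- Bonds: this is a reconnection. The oxygen of the anisyl-side C=O and the hydrogen of the C7 hydroxyl are replaced by one sp2 CH, double-bonded to the former carbonyl carbon and single-bonded to the phenol oxygen. Read forwards, the i-C2=i-C3 and i-O1–i-C2 bonds of 5 are broken and i-C2 leaves.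
- Reason: this one atom removes both troublesome functions, the diketone and the phenol that competes with its neighbour.
- Gain: a sensitive, hard-to-pattern benzil becomes a robust tricyclic pyrone two steps from a purchasable compound. The OH/OMe question also disappears, since the free OH can come only from i-O1.
- Demand: an electron-poor enol-ether C=C must be cleaved in the presence of the electron-rich C3=C4 olefin. A secondary amine meets this by turning the acceptor olefin of 5 into the donor olefin of 6, which an electrophilic oxidant then prefers over everything else in the molecule.

**5 ⇒ 4.**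
- Bonds: the O–CH3 bond on i-C5 is cut.
- Reason: in 4 this oxygen is the only hydroxyl left, so the methylation needs no selectivity.
- Gain: one carbon, and a free i-5-OH that is needed one step earlier as a directing neighbour.
- Demand: a chelated, peri-flanked hydroxyl must be alkylated without a nucleophilic base that would open the pyrone.

**4 ⇒ 1 + 2 (by way of 3).**
- Bonds: the pyran ring is removed by cutting i-C6–C(H)= (C4a–C4 in 8) and i-O7–CMe2 (O1–C2 in 8).
- Reason: the five-carbon unit is an enal, and the ring closes by electrocyclisation of 3.
- Gain: a full ring is removed, and the plan arrives at two articles of commerce.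
- Demand: attack must occur at i-C6 and not at i-C8, and closure must go onto i-O7 and not i-O5. In 1, i-C6 lies between two free hydroxyl groups while i-C8 has the weakly donating pyrone oxygen as one neighbour, and the i-5-OH is held in a chelate. In an open benzil the same inherent bias would point to the wrong carbon.

## Other disconnections considered

**Alternative 1:** (the first that comes to mind)
- Cut: the aryl–acyl bond C6–C(=O), with the anisyl-side carbonyl stepped down to CH2.
- Forward key step: Hoesch or Friedel–Crafts acylation of 5-methoxy-2,2-dimethyl-2H-chromen-7-ol A1 with a 4-methoxyphenylacetyl donor to give the deoxybenzoin A2, followed by Riley oxidation of the methylene group.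
- Ground for preferring the chosen plan: in A1 both C6 and C8 are ortho to the free hydroxyl and each is flanked by two oxygens, so nothing in the structure directs the acyl group to C6. The strong Brønsted or Lewis acids of the acylation also protonate the styrene-type pyran olefin. A1 is not purchasable, and making it already requires the threefold differentiation of the phloroglucinol oxygens, so the hard problem is only moved and the step count rises.

**Alternative 2:**
- Cut: the C6–C bond, with the C2 unit traced back to an alkyne.
- Forward key step: Sonogashira coupling of the iodide A3 with the anisyl-substituted terminal alkyne to give the tolane A4, then alkyne-to-diketone oxidation and removal of the acetal.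
- Ground for preferring the chosen plan: A3 needs an iodine placed between two alkoxy groups, which is the same C6/C8 site problem. The C7 oxygen must be protected, because a free o-alkynylphenol closes 5-endo-dig to a 2-arylbenzofuran. The electrophilic oxidants that convert alkynes into diketones have no mechanistic reason to spare the more electron-rich chromene olefin. The sequence is at least twice as long.

**Alternative 3:**
- Cut: the pyran ring (C4–C4a and O1–C2) on the finished benzil A5.
- Forward key step: annulation of A5 with 2 through an o-quinone methide.
- Ground for preferring the chosen plan: in A5 the most nucleophilic ring carbon is the one between the two free hydroxyl groups. The inherent course therefore leads to the 5-hydroxy-7-methoxy isomer A6 and not to 8. In addition, the base-sensitive α-diketone would be exposed to the basic annulation medium. The chosen plan uses the same annulation but inverts its bias by tying the misdirecting oxygen into the pyrone ring.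

Key step: step 3

Remark on stereochemistry: the SMILES carries no stereodescriptor and the structure has no stereogenic element, so "single enantiomer" is taken to mean the one achiral compound.
Remark on supply: 1 (biochanin A) and 2 (prenal) are taken as articles of commerce.

## Route

Step 1
Reactants: 1 biochanin A [5,7-dihydroxy-3-(4-methoxyphenyl)-4H-chromen-4-one]; 2 3-methylbut-2-enal (prenal)
Product: 4 4'-O-methylalpinumisoflavone [5-hydroxy-7-(4-methoxyphenyl)-2,2-dimethyl-2H,6H-pyrano[3,2-g]chromen-6-one], via o-quinone methide 3 (not isolated)
Conditions: 2 (2 equiv), Ca(OH)2 (2 equiv), MeOH, rt; then 1 M HCl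
Reagents that add atoms: none
Why: Base-mediated chromene annulation (aldol-type C-alkylation of the phenoxide by the enal, loss of water to o-quinone methide 3, oxa-6π electrocyclisation). i-C6 lies between the two free hydroxyl groups and is the usual site of C-alkylation in phenoxides of 5,7-dihydroxyisoflavones, whereas i-C8 has the weakly donating pyrone i-O1 as second neighbour; closure goes to i-O7 because the ionised 7-oxygen becomes the carbonyl of 3 while the i-5-OH stays in its chelate with i-C4=O. No stereocentre is formed.

Step 2
Reactants: 4 4'-O-methylalpinumisoflavone
Product: 5 O,O-dimethylalpinumisoflavone [5-methoxy-7-(4-methoxyphenyl)-2,2-dimethyl-2H,6H-pyrano[3,2-g]chromen-6-one]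
Conditions: MeI (3 equiv), K2CO3 (3 equiv), dry DMF, 50 °C
Reagents that add atoms: iodomethane, CI
Why: Williamson ether synthesis; the i-5-OH is the only acidic proton left, so no selectivity is needed, and excess reagent with gentle heating in a dipolar aprotic solvent should overcome the hydrogen bond to i-C4=O. Anhydrous carbonate does not attack i-C2 of the pyrone, and the chromene olefin and the aryl ethers are inert.

Step 3
Reactants: 5 O,O-dimethylalpinumisoflavone
Product: 8 1-(7-hydroxy-5-methoxy-2,2-dimethyl-2H-chromen-6-yl)-2-(4-methoxyphenyl)ethane-1,2-dione (target), via enaminone 6 (not isolated), via amino-dioxetane 7 (not isolated)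
Conditions: pyrrolidine (5 equiv), dry MeCN, 60 °C; evaporate; O2, tetraphenylporphyrin (1 mol %), CH2Cl2, Na lamp (589 nm), −78 to −20 °C; aq. citric acid wash
Reagents that add atoms: dioxygen, O=O (one oxygen atom becomes the new carbonyl oxygen of 8); pyrrolidine, C1CCNC1 (its atoms are present in 6 and 7 only)
Why: Pyrrolidine adds to the electrophilic i-C2 of the γ-pyrone (aza-Michael addition to a vinylogous ester) and the enolate expels the i-O1 phenoxide (E1cB), the known ring opening of chromones and isoflavones by secondary amines, which gives enaminone 6 and already frees the C7 hydroxyl. Singlet oxygen, an electrophile, then adds across the Cα=Cβ bond of 6 in a formal [2+2] mode (through a perepoxide or iminium–peroxide zwitterion) to give amino-dioxetane 7, whose four-membered ring cycloreverts below 0 °C to the new C=O of 8 and pyrrolidine-1-carbaldehyde, which carries away the former i-C2. The closest known reaction type is the dye-sensitised photooxygenative cleavage of β-enamino ketones to α-diketones, run here directly on the crude ring-opened isoflavone. No ring of 8 is closed and no stereocentre of 8 is made; the two centres of 7 are transient and their configuration has no consequence. The selectivity needed is enamine C=C against the chromene C3=C4 bond, the phenol ring and the anisyl ring: the amine inverts the pyrone olefin from acceptor to donor, the two ortho substituents twist the aroyl group out of conjugation so that 6 reacts almost as a simple enamine, and the chromene olefin is only a styrene-type bond without allylic hydrogen, closed to the ene reaction and slow in [2+2] and [4+2] modes. Light near 589 nm is absorbed by the sensitiser alone, so neither the α-diketone of 8 nor the photochromic chromene is excited, and removal of excess amine before irradiation keeps the phenol un-ionised and spares 8 from amine addition. Since the free hydroxyl can arise only from i-O1, the step fixes at once the diketone, its place between C5 and C7, and the OH/OMe pattern.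

## Compound list

1 | biochanin A, 5,7-dihydroxy-3-(4-methoxyphenyl)-4H-chromen-4-one | COc1ccc(cc1)C2=COc3cc(O)cc(O)c3C2=O | starting material
2 | 3-methylbut-2-enal (prenal) | CC(C)=CC=O | starting material
3 | o-quinone methide, (6Z)-5-hydroxy-3-(4-methoxyphenyl)-6-(3-methylbut-2-en-1-ylidene)-4H-chromene-4,7(6H)-dione | COc1ccc(cc1)C2=COC3=CC(=O)/C(=C\C=C(C)C)C(O)=C3C2=O | intermediate
4 | 4'-O-methylalpinumisoflavone, 5-hydroxy-7-(4-methoxyphenyl)-2,2-dimethyl-2H,6H-pyrano[3,2-g]chromen-6-one | COc1ccc(cc1)C4=COc2cc3OC(C)(C)C=Cc3c(O)c2C4=O | intermediate
5 | O,O-dimethylalpinumisoflavone, 5-methoxy-7-(4-methoxyphenyl)-2,2-dimethyl-2H,6H-pyrano[3,2-g]chromen-6-one | COc1ccc(cc1)C4=COc2cc3OC(C)(C)C=Cc3c(OC)c2C4=O | intermediate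
6 | enaminone, (E)-1-(7-hydroxy-5-methoxy-2,2-dimethyl-2H-chromen-6-yl)-2-(4-methoxyphenyl)-3-(pyrrolidin-1-yl)prop-2-en-1-one | COc1ccc(cc1)/C(=C\N2CCCC2)C(=O)c3c(O)cc4OC(C)(C)C=Cc4c3OC | intermediate
7 | amino-dioxetane, (7-hydroxy-5-methoxy-2,2-dimethyl-2H-chromen-6-yl)[3-(4-methoxyphenyl)-4-(pyrrolidin-1-yl)-1,2-dioxetan-3-yl]methanone, racemic, aryl and pyrrolidinyl cis (one enantiomer drawn) | COc1ccc(cc1)[C@]2(C(=O)c3c(O)cc4OC(C)(C)C=Cc4c3OC)OO[C@@H]2N5CCCC5 | intermediate
8 | 1-(7-hydroxy-5-methoxy-2,2-dimethyl-2H-chromen-6-yl)-2-(4-methoxyphenyl)ethane-1,2-dione (CNP0170833.0, achiral) | COc1ccc(C(=O)C(=O)c2c(O)cc3c(c2OC)C=CC(C)(C)O3)cc1 | target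

## Step count and least certain steps

Total step count: 3. Longest linear sequence: 3 steps (1 → 4 → 5 → 8).

**Step 3 (key step).**
- Ring opening may be incomplete or reversible, because the phenol can re-add intramolecularly to the enamine carbon and expel pyrrolidine during the solvent change.
- Adventitious water may cause hydrolytic loss of the formyl carbon before oxidation.
- Singlet oxygen may attack the chromene olefin, or the phenolate if residual amine ionises the phenol.
- Fallback: the excision and the oxidation are separated. The fallback sets out from 5. Classical alkaline deformylation of the isoflavone (KOH, aqueous EtOH, reflux) should give the deoxybenzoin 1-(7-hydroxy-5-methoxy-2,2-dimethyl-2H-chromen-6-yl)-2-(4-methoxyphenyl)ethan-1-one F1 (the same structure as A2). Riley oxidation of its activated methylene group (SeO2, aqueous dioxane, 90 °C) should be tolerated by the chromene olefin, which has no allylic hydrogen. This returns to the route at 8.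

**Step 1.**
- Site selectivity between i-C6 and i-C8 may be poor, since both carbons are activated by all three ring oxygens.
- Base-induced self-condensation of the enal may compete with a slow C-alkylation of the sparingly soluble calcium phenoxide.
- Fallback: bond formation and ring closure are separated. The fallback sets out from 1. Nuclear C-prenylation of the phenoxide (prenyl bromide, NaOMe, MeOH) should give 5,7-dihydroxy-3-(4-methoxyphenyl)-6-(3-methylbut-2-en-1-yl)-4H-chromen-4-one F2, which can be freed from any i-C8 isomer at this open-chain stage. DDQ-mediated dehydrogenative cyclisation (dioxane, reflux) then passes through the same o-quinone methide, closes onto i-O7, and returns to the route at 4.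

**Step 2.**
- Alkylation may be incomplete, because the hydroxyl is chelated to i-C4=O and crowded by the peri hydrogen of the pyran ring.
- If forcing conditions meet traces of water, hydroxide may open the pyrone ring.
- Fallback: the oxygen is methylated at a metal instead of as a free phenoxide. The fallback sets out from 4. A Chan–Lam-type oxidative O-methylation (methylboronic acid, Cu(OAc)2, pyridine, air, 1,2-dichloroethane, 80 °C) uses the i-5-O/i-4-C=O chelate site as a bidentate ligand for copper, so the chelation that hinders SN2 alkylation helps here. This returns to the route at 5 and makes no new compound (F0).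

## Further compounds

F1 | step 3 | 1-(7-hydroxy-5-methoxy-2,2-dimethyl-2H-chromen-6-yl)-2-(4-methoxyphenyl)ethan-1-one | COc1ccc(CC(=O)c2c(O)cc3OC(C)(C)C=Cc3c2OC)cc1
F2 | step 1 | 5,7-dihydroxy-3-(4-methoxyphenyl)-6-(3-methylbut-2-en-1-yl)-4H-chromen-4-one | COc1ccc(cc1)C2=COc3cc(O)c(CC=C(C)C)c(O)c3C2=O
F0 | step 2 | none | none
A1 | alternative 1 | 5-methoxy-2,2-dimethyl-2H-chromen-7-ol | COc1cc(O)cc2OC(C)(C)C=Cc12
A2 | alternative 1 | 1-(7-hydroxy-5-methoxy-2,2-dimethyl-2H-chromen-6-yl)-2-(4-methoxyphenyl)ethan-1-one | COc1ccc(CC(=O)c2c(O)cc3OC(C)(C)C=Cc3c2OC)cc1
A3 | alternative 2 | 6-iodo-5-methoxy-7-(methoxymethoxy)-2,2-dimethyl-2H-chromene | COCOc1cc2OC(C)(C)C=Cc2c(OC)c1I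
A4 | alternative 2 | 5-methoxy-7-(methoxymethoxy)-6-[(4-methoxyphenyl)ethynyl]-2,2-dimethyl-2H-chromene | COCOc1cc2OC(C)(C)C=Cc2c(OC)c1C#Cc3ccc(OC)cc3
A5 | alternative 3 | 1-(2,4-dihydroxy-6-methoxyphenyl)-2-(4-methoxyphenyl)ethane-1,2-dione | COc1ccc(cc1)C(=O)C(=O)c2c(O)cc(O)cc2OC
A6 | alternative 3 | 1-(5-hydroxy-7-methoxy-2,2-dimethyl-2H-chromen-6-yl)-2-(4-methoxyphenyl)ethane-1,2-dione | COc1ccc(cc1)C(=O)C(=O)c2c(O)c3C=CC(C)(C)Oc3cc2OC
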